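The runs were computed for substances that don't exist.

If a target climbs, falls and then stands still, count half-lives of that fall before you judge what any further step can do.

common to all: starting material 0.10 M; free enzyme 0.0081 mol%; temperature 20 °C
- ochre: second substrate 0.50 equiv; the very flask that is asked about, followed so far
- flask: second substrate 0.500 equiv; time 40 h

ochre run (percent of the starting material charged)

| time / h | target / % | starting material / % |
|---|---|---|
| 2.00 | 59.6 | 18.0 |
| 6.00 | 38.0 | 1.9 |
| 12.0 | 28.2 | 1.2 |
| 20.0 | 26.1 | 0.5 |
| 25.0 | 26.4 | 1.2 |
| 30.0 | 26.6 | 0 |

(readings scatter by 1 percentage point)

- what is taken out of target is counted as made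
- the analysis behind the earlier runs scatters by 1 percentage point, standard deviation
- additions bring no volume worth counting
- the earlier runs do not show what temperature does; that part of a forecast is a guess

- gamma: at 40 h add free enzyme, 100% of the amount charged, then wait 20 h
- delta: at 40 h take out 90% of the target then present, then wait 20 h
- alpha: change nothing and wait 20 h more
- eta: at 40 h raise the temperature by 10 K, then wait 20 h

1. target, in percent of the starting material first charged, at 40 h
2. the option that brings most further target ("none" if no option brings more than 2 percentage points) (gamma / delta / alpha / eta / none)
3. target present, with what was taken out counted in, in percent of the starting material first charged, after gamma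
4. target present, with what was taken out counted in, in percent of the starting material first charged, after eta

Build the ochre flask up one process at a time. With the main step by itself, starting material simply becomes target, so at 6.00 h you expect

target = 98.1%, against 38.0% read.

Something therefore takes target away. Add a one-way loss that keeps its pace, and target should go on falling, but it reads 26.1% at 20.0 h and 26.6% at 30.0 h. So add the last process: the loss also runs back, and target settles at a plateau, read as the mean of the last three readings:

plateau = 26.4%.

Now take the excess of target above that plateau, from 6.00 h on, where starting material reads 1.9%, and ask how long it needs to fall by a factor of 2: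

excess half-life = 2.25 h.

This excess half-life is a reading and carries the scatter. The wait of 20 h is longer, at 8.89 half-lives, so this reckoning treats the flask as balanced (thermodynamic control). This reckoning then puts target at 40 h at the plateau and expects no gain from fresh enzyme or more time. Taking out 90% of the target leaves a pool that rebalances to the same share:

pool = 76.3%, target in the pool afterwards = 20.1%, total = 43.8%, a gain of 17 percentage points.

Warming is a guess here, so this reckoning leaves it at the plateau.

The forecast parts from this reckoning on the best option and on gamma. It says 26.4% now, best option none, 5% after gamma and 26.4% after eta, on the ground that “the flask is simply dead, not balanced”.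

The flask gives 25.6% at 40.0 h, and the best option is delta, with a gain of 17 points. Gamma ends at 25.6% and eta at 24.9%.

    target ⇌ isomer of the product (K = 2.90, k = 8.10 × 10⁻⁵ /s, Ea = 87.0 kJ/mol, ΔH = 3.00 kJ/mol)
    second substrate + free enzyme ⇌ complex B (K = 22.0 /M, k = 240 /M/s, Ea = 46.0 kJ/mol, ΔH = −17.0 kJ/mol)
    complex B → free enzyme + second product (k = 70.0 /s, Ea = 57.0 kJ/mol)
    free enzyme ⇌ dormant form (K = 2.50, k = 3.60 × 10⁻⁵ /s, Ea = 97.0 kJ/mol, ΔH = −33.0 kJ/mol)
    free enzyme → unfolded enzyme (k = 6.10 × 10⁻⁶ /s, Ea = 217 kJ/mol)
    starting material + free enzyme ⇌ complex A (K = 13.0 /M, k = 330 /M/s, Ea = 36.0 kJ/mol, ΔH = −16.0 kJ/mol)
    complex A → free enzyme + target (k = 4.40 /s, Ea = 71.0 kJ/mol)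
    (constants at 20 °C)

Target turns into isomer of the product with a half-life, by the forward rate of that step taken by itself, of 2.4 h, far shorter than the 40 h of the run, and at that time this flask holds 25.6% target and 74.4% isomer. In the neighbour flask kept at −5 °C, target still stands at 75.3% after 40.0 h; counting the whole charge as target from the start and measuring against the plateau read in the ochre run, that comes to 0.590 half-lives, fewer than the 17.8 that the excess half-life read at 20 °C fits into the same time.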